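**Retrosynthetic overview**
1. Target ⇒ two successive Z-selective Wittig olefinations of a C4 bis-phosphonium linker (from 1,4-dibromobutane) with the two epimeric hydroxy-pyranones 13 (fragment b, all-trans) and 19 (fragment a, OH cis to isopropenyl).
2. 13 and 19 ⇒ one cyclopentenyl-pyran ketal 9: trans epoxide + isopropenyl Grignard/CuI for b; cis epoxide + the same opening, then oxidation and chelation-controlled reduction for a.
3. 9 ⇒ enone 7 by an enantioselective C-glycosylation of the Achmatowicz acetate 6 with (S)-cyclopentenylsilane 3 (new step).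
4. Pyranone ring ⇒ furfuryl alcohol by oxidative ring expansion (Achmatowicz), the key step. It is the only ring built in the route and is made first; the cyclopentane ring comes intact from cyclopentadiene and the oxiranes are transient.

Assumption: the SMILES is read literally, so the two halves are epimers at the isopropenyl-bearing carbon (R in the half written first = fragment a, S in the other = fragment b).

**Route**

Step 1
Reactants: 1 cyclopenta-1,3-diene (freshly cracked from its dimer)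
Product: 3 (S)-cyclopent-2-en-1-yl(trimethyl)silane, via (S)-trichloro(cyclopent-2-en-1-yl)silane 2 (not isolated)
Conditions: HSiCl3, [PdCl(η3-C3H5)]2 (0.1 mol %), 2-(diphenylphosphino)-2'-methoxy-1,1'-binaphthyl (0.2 mol %; the ligand antipode that gives the S silane is used), neat, 0 to 20 °C; then MeMgBr (3.5 equiv), Et2O, 0 to 20 °C
Reagents that add atoms: trichlorosilane (Cl[SiH](Cl)Cl); methylmagnesium bromide (C[Mg]Br)
Why: asymmetric 1,4-hydrosilylation of the diene through a π-allyl palladium silyl intermediate sets the allylic C–Si centre (S), and Grignard methylation at silicon does not touch it.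

Step 2
Reactants: 4 furfuryl alcohol
Product: 5 6-hydroxy-2H-pyran-3(6H)-one (racemic)
Conditions: NBS (1.05 equiv), NaHCO3 (2 equiv), THF–H2O (4:1), 0 °C
Reagents that add atoms: water (O)
Why: Achmatowicz oxidative ring expansion: 2,5-oxidation of the furan, hydrolysis to the cis-enedione and closure of the primary hydroxyl onto the aldehyde turn the five-membered furan into the six-membered pyranone; the lactol centre is erased in step 4.

Step 3
Reactants: 5 6-hydroxy-2H-pyran-3(6H)-one (racemic)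
Product: 6 6-acetoxy-2H-pyran-3(6H)-one (racemic)
Conditions: Ac2O, pyridine, 4-(dimethylamino)pyridine (5 mol %), CH2Cl2, 0 °C
Reagents that add atoms: acetic anhydride (CC(=O)OC(C)=O)
Why: O-acylation of the lactol installs an ionisable anomeric leaving group; its configuration does not matter because the carbon becomes planar in step 4.

Step 4
Reactants: 6 6-acetoxy-2H-pyran-3(6H)-one (racemic); 3 (S)-cyclopent-2-en-1-yl(trimethyl)silane
Product: 7 (6R)-6-[(1S)-cyclopent-2-en-1-yl]-2H-pyran-3(6H)-one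
Conditions: chiral imidodiphosphorimidate Brønsted acid (IDPi) built from two identical 3,3'-bis[3,5-bis(trifluoromethyl)phenyl]-1,1'-bi-2-naphthol units with P=N–SO2CF3 groups (3 mol %; the enantiomer giving the 6R product is used), 3 (1.5 equiv), toluene, −60 °C
Reagents that add atoms: none
Why: Proposed new method: the confined acid is silylated by 3 to a silylium imidodiphosphorimidate, which abstracts acetate from racemic 6 to give the achiral 3-oxo-2H-pyranylium (oxocarbenium) ion paired with the chiral anion; the anion leaves one face of C6 open (6R, enantioconvergent), anti SE2' attack of the (S)-allylsilane fixes the cyclopentenyl centre as S, and loss of Me3Si regenerates the silylium catalyst; closest known reactions are the Lewis acid Hosomi–Sakurai C-glycosylation of Achmatowicz acetates and counteranion-directed additions of silyl nucleophiles to cyclic oxocarbenium ions from lactol acetates.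

Step 5
Reactants: 7 (6R)-6-[(1S)-cyclopent-2-en-1-yl]-2H-pyran-3(6H)-one
Product: 8 (6R)-6-[(1S)-cyclopent-2-en-1-yl]dihydro-2H-pyran-3(4H)-one
Conditions: Cu(OAc)2·H2O (3 mol %), 1,2-bis(diphenylphosphino)benzene (3 mol %), PhMe2SiH (1.3 equiv), t-BuOH (1.3 equiv), toluene, 20 °C
Reagents that add atoms: none
Why: CuH conjugate reduction (1,4-hydride delivery, then protonation of the copper enolate by t-BuOH) saturates only the enone C=C; the isolated cyclopentene and both stereocentres are untouched.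

Step 6
Reactants: 8 (6R)-6-[(1S)-cyclopent-2-en-1-yl]dihydro-2H-pyran-3(4H)-one
Product: 9 (8R)-8-[(1S)-cyclopent-2-en-1-yl]-1,4,7-trioxaspiro[4.5]decane
Conditions: ethylene glycol (5 equiv), pyridinium p-toluenesulfonate (10 mol %), benzene, reflux, Dean–Stark
Reagents that add atoms: ethane-1,2-diol (OCCO)
Why: acid-catalysed ketalisation masks the ketone for the organometallic, oxidation and hydride steps; no stereocentre is alpha to the carbonyl.

Step 7
Reactants: 9 (8R)-8-[(1S)-cyclopent-2-en-1-yl]-1,4,7-trioxaspiro[4.5]decane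
Product: 10 (8R)-8-[(1R,2R,5S)-6-oxabicyclo[3.1.0]hexan-2-yl]-1,4,7-trioxaspiro[4.5]decane
Conditions: mCPBA (1.2 equiv), CH2Cl2, 0 °C
Reagents that add atoms: 3-chloroperoxybenzoic acid (OOC(=O)c1cccc(Cl)c1)
Why: Prilezhaev epoxidation on the face anti to the allylic pyranyl substituent gives the trans epoxide; the minor cis isomer is compound 15 and is fed into step 10.

Step 8
Reactants: 10 (8R)-8-[(1R,2R,5S)-6-oxabicyclo[3.1.0]hexan-2-yl]-1,4,7-trioxaspiro[4.5]decane; 11 isopropenylmagnesium bromide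
Product: 13 (6R)-6-[(1S,2S,3S)-2-hydroxy-3-(prop-1-en-2-yl)cyclopentyl]dihydro-2H-pyran-3(4H)-one, via (1S,2S,5S)-2-(prop-1-en-2-yl)-5-[(8R)-1,4,7-trioxaspiro[4.5]decan-8-yl]cyclopentan-1-ol 12 (not isolated)
Conditions: 11 (3 equiv), CuI (15 mol %), THF, −30 to 0 °C; then 2 M HCl, THF, 20 °C
Reagents that add atoms: water (O)
Why: CuI-catalysed SN2 opening of the epoxide at the carbon remote from the pyranyl group, with inversion, puts isopropenyl trans to OH and OH trans to the pyranyl group (all-trans, fragment b); the acid quench then hydrolyses the dioxolane.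

Step 9
Reactants: 9 (8R)-8-[(1S)-cyclopent-2-en-1-yl]-1,4,7-trioxaspiro[4.5]decane
Product: 15 (8R)-8-[(1S,2R,5R)-6-oxabicyclo[3.1.0]hexan-2-yl]-1,4,7-trioxaspiro[4.5]decane, via (1R,2R,3R)-2-bromo-3-[(8R)-1,4,7-trioxaspiro[4.5]decan-8-yl]cyclopentan-1-ol 14 (not isolated)
Conditions: NBS (1.1 equiv), THF–H2O (3:1), 0 °C; then K2CO3 (2 equiv), MeOH, 20 °C
Reagents that add atoms: water (O)
Why: the bromonium ion forms anti to the pyranyl group and water opens it trans at the remote carbon; intramolecular Williamson closure then places the oxirane on the same face as the pyranyl group, the cis epoxide that peracid does not give.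

Step 10
Reactants: 15 (8R)-8-[(1S,2R,5R)-6-oxabicyclo[3.1.0]hexan-2-yl]-1,4,7-trioxaspiro[4.5]decane; 11 isopropenylmagnesium bromide
Product: 16 (1R,2R,5S)-2-(prop-1-en-2-yl)-5-[(8R)-1,4,7-trioxaspiro[4.5]decan-8-yl]cyclopentan-1-ol
Conditions: 11 (3 equiv), CuI (15 mol %), THF, −30 to 0 °C; then aq. NH4Cl
Reagents that add atoms: none
Why: the same SN2 opening at the carbon remote from the branched centre, now from the face opposite the pyranyl group, sets the isopropenyl carbon as R (isopropenyl trans to the pyranyl group).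

Step 11
Reactants: 16 (1R,2R,5S)-2-(prop-1-en-2-yl)-5-[(8R)-1,4,7-trioxaspiro[4.5]decan-8-yl]cyclopentan-1-ol
Product: 17 (2R,5R)-2-(prop-1-en-2-yl)-5-[(8R)-1,4,7-trioxaspiro[4.5]decan-8-yl]cyclopentan-1-one
Conditions: Dess–Martin periodinane (1.3 equiv), pyridine (3 equiv), CH2Cl2, 0 to 20 °C
Reagents that add atoms: none
Why: Dess–Martin oxidation under buffered, base-free conditions gives the 2,5-trans ketone without epimerising the allylic alpha carbon or triggering beta-alkoxy elimination; 17 is used at once.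

Step 12
Reactants: 17 (2R,5R)-2-(prop-1-en-2-yl)-5-[(8R)-1,4,7-trioxaspiro[4.5]decan-8-yl]cyclopentan-1-one
Product: 19 (6R)-6-[(1S,2S,3R)-2-hydroxy-3-(prop-1-en-2-yl)cyclopentyl]dihydro-2H-pyran-3(4H)-one, via (1S,2R,5S)-2-(prop-1-en-2-yl)-5-[(8R)-1,4,7-trioxaspiro[4.5]decan-8-yl]cyclopentan-1-ol 18 (not isolated)
Conditions: Zn(BH4)2 (1.5 equiv), Et2O, −40 °C; then 2 M HCl, THF, 20 °C
Reagents that add atoms: water (O)
Why: chelation-controlled reduction: Zn(BH4)2 bridges the carbonyl and the pyran oxygen, which ties the pyranyl group back, so hydride enters anti to the isopropenyl group and gives the alcohol cis to isopropenyl and trans to the pyranyl group (1S, fragment a); acid then removes the ketal.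

Step 13
Reactants: 20 1,4-dibromobutane
Product: 21 butane-1,4-diylbis(triphenylphosphonium) dibromide
Conditions: PPh3 (2.2 equiv), MeCN, reflux
Reagents that add atoms: triphenylphosphine (c1ccc(cc1)P(c1ccccc1)c1ccccc1)
Why: double SN2 quaternisation of phosphorus by the primary dibromide.

Step 14
Reactants: 21 butane-1,4-diylbis(triphenylphosphonium) dibromide; 13 (6R)-6-[(1S,2S,3S)-2-hydroxy-3-(prop-1-en-2-yl)cyclopentyl]dihydro-2H-pyran-3(4H)-one
Product: 23 {(4Z)-4-[(6R)-6-[(1S,2S,3S)-2-hydroxy-3-(prop-1-en-2-yl)cyclopentyl]dihydro-2H-pyran-3(4H)-ylidene]butyl}triphenylphosphonium bromide, via triphenyl[4-(triphenyl-λ5-phosphanylidene)butyl]phosphonium bromide 22 (not isolated)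
Conditions: 21 (3 equiv), KN(SiMe3)2 (3 equiv), THF–HMPA (10:1), −78 °C; then 13 (1 equiv), −78 to 20 °C; aq. NH4Br work-up
Reagents that add atoms: none
Why: Wittig olefination with the mono-ylide; salt-free non-stabilised ylides add to alpha-alkoxy ketones so that the new alkyl chain ends cis to the CH2–O carbon (Z), the excess bis-salt keeps olefination to one end, and the hydroxyl is far less acidic than the phosphonium alpha-CH.

Step 15
Reactants: 23 {(4Z)-4-[(6R)-6-[(1S,2S,3S)-2-hydroxy-3-(prop-1-en-2-yl)cyclopentyl]dihydro-2H-pyran-3(4H)-ylidene]butyl}triphenylphosphonium bromide; 19 (6R)-6-[(1S,2S,3R)-2-hydroxy-3-(prop-1-en-2-yl)cyclopentyl]dihydro-2H-pyran-3(4H)-one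
Product: 25 the target (1S,2R,5S)-2-(prop-1-en-2-yl)-5-[(2R,5Z)-5-{(4Z)-4-[(6R)-6-[(1S,2S,3S)-2-hydroxy-3-(prop-1-en-2-yl)cyclopentyl]dihydro-2H-pyran-3(4H)-ylidene]butylidene}oxan-2-yl]cyclopentan-1-ol, via (1S,2S,5S)-2-(prop-1-en-2-yl)-5-{(2R,5Z)-5-[4-(triphenyl-λ5-phosphanylidene)butylidene]oxan-2-yl}cyclopentan-1-ol 24 (not isolated)
Conditions: KN(SiMe3)2 (1.05 equiv), THF–HMPA (10:1), −78 °C; then 19 (1 equiv), −78 to 20 °C
Reagents that add atoms: none
Why: the second Z-selective Wittig olefination of an alpha-alkoxy ketone (chain cis to CH2–O again) joins fragment a to fragment b and completes the 1,5-diene.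

**Compound list**
1 | cyclopenta-1,3-diene | C1=CC=CC1 | starting material
2 | (S)-trichloro(cyclopent-2-en-1-yl)silane | Cl[Si](Cl)(Cl)[C@H]1CCC=C1 | intermediate
3 | (S)-cyclopent-2-en-1-yl(trimethyl)silane | C[Si](C)(C)[C@H]1CCC=C1 | intermediate
4 | furfuryl alcohol (furan-2-ylmethanol) | OCc1ccco1 | starting material
5 | 6-hydroxy-2H-pyran-3(6H)-one (racemic) | OC1OCC(=O)C=C1 | intermediate
6 | 6-acetoxy-2H-pyran-3(6H)-one (racemic) | CC(=O)OC1OCC(=O)C=C1 | intermediate
7 | (6R)-6-[(1S)-cyclopent-2-en-1-yl]-2H-pyran-3(6H)-one | O=C1C=C[C@H]([C@H]2CCC=C2)OC1 | intermediate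
8 | (6R)-6-[(1S)-cyclopent-2-en-1-yl]dihydro-2H-pyran-3(4H)-one | O=C1CC[C@H]([C@H]2CCC=C2)OC1 | intermediate
9 | (8R)-8-[(1S)-cyclopent-2-en-1-yl]-1,4,7-trioxaspiro[4.5]decane | O1CCOC12CC[C@H]([C@H]3CCC=C3)OC2 | intermediate
10 | (8R)-8-[(1R,2R,5S)-6-oxabicyclo[3.1.0]hexan-2-yl]-1,4,7-trioxaspiro[4.5]decane (oxirane trans to the pyranyl group) | O1CCOC12CC[C@H]([C@H]3CC[C@@H]4O[C@@H]43)OC2 | intermediate
11 | isopropenylmagnesium bromide (prop-1-en-2-ylmagnesium bromide) | C=C(C)[Mg]Br | starting material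
12 | (1S,2S,5S)-2-(prop-1-en-2-yl)-5-[(8R)-1,4,7-trioxaspiro[4.5]decan-8-yl]cyclopentan-1-ol | O1CCOC12CC[C@H]([C@H]3CC[C@@H](C(C)=C)[C@@H]3O)OC2 | intermediate
13 | (6R)-6-[(1S,2S,3S)-2-hydroxy-3-(prop-1-en-2-yl)cyclopentyl]dihydro-2H-pyran-3(4H)-one (fragment b) | O=C1CC[C@H]([C@H]2CC[C@@H](C(C)=C)[C@@H]2O)OC1 | intermediate
14 | (1R,2R,3R)-2-bromo-3-[(8R)-1,4,7-trioxaspiro[4.5]decan-8-yl]cyclopentan-1-ol | O1CCOC12CC[C@H]([C@H]3CC[C@@H](O)[C@@H]3Br)OC2 | intermediate
15 | (8R)-8-[(1S,2R,5R)-6-oxabicyclo[3.1.0]hexan-2-yl]-1,4,7-trioxaspiro[4.5]decane (oxirane cis to the pyranyl group) | O1CCOC12CC[C@H]([C@H]3CC[C@H]4O[C@H]43)OC2 | intermediate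
16 | (1R,2R,5S)-2-(prop-1-en-2-yl)-5-[(8R)-1,4,7-trioxaspiro[4.5]decan-8-yl]cyclopentan-1-ol | O1CCOC12CC[C@H]([C@H]3CC[C@H](C(C)=C)[C@H]3O)OC2 | intermediate
17 | (2R,5R)-2-(prop-1-en-2-yl)-5-[(8R)-1,4,7-trioxaspiro[4.5]decan-8-yl]cyclopentan-1-one | O1CCOC12CC[C@H]([C@H]3CC[C@H](C(C)=C)C3=O)OC2 | intermediate
18 | (1S,2R,5S)-2-(prop-1-en-2-yl)-5-[(8R)-1,4,7-trioxaspiro[4.5]decan-8-yl]cyclopentan-1-ol | O1CCOC12CC[C@H]([C@H]3CC[C@H](C(C)=C)[C@@H]3O)OC2 | intermediate
19 | (6R)-6-[(1S,2S,3R)-2-hydroxy-3-(prop-1-en-2-yl)cyclopentyl]dihydro-2H-pyran-3(4H)-one (fragment a) | O=C1CC[C@H]([C@H]2CC[C@H](C(C)=C)[C@@H]2O)OC1 | intermediate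
20 | 1,4-dibromobutane | BrCCCCBr | starting material
21 | butane-1,4-diylbis(triphenylphosphonium) dibromide | [Br-].[Br-].c1ccc(cc1)[P+](c1ccccc1)(c1ccccc1)CCCC[P+](c1ccccc1)(c1ccccc1)c1ccccc1 | intermediate
22 | triphenyl[4-(triphenyl-λ5-phosphanylidene)butyl]phosphonium bromide | [Br-].c1ccc(cc1)P(c1ccccc1)(c1ccccc1)=CCCC[P+](c1ccccc1)(c1ccccc1)c1ccccc1 | intermediate
23 | {(4Z)-4-[(6R)-6-[(1S,2S,3S)-2-hydroxy-3-(prop-1-en-2-yl)cyclopentyl]dihydro-2H-pyran-3(4H)-ylidene]butyl}triphenylphosphonium bromide | [Br-].c1ccc(cc1)[P+](c1ccccc1)(c1ccccc1)CCC/C=C1/CC[C@H]([C@H]2CC[C@@H](C(C)=C)[C@@H]2O)OC1 | intermediate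
24 | (1S,2S,5S)-2-(prop-1-en-2-yl)-5-{(2R,5Z)-5-[4-(triphenyl-λ5-phosphanylidene)butylidene]oxan-2-yl}cyclopentan-1-ol | c1ccc(cc1)P(c1ccccc1)(c1ccccc1)=CCC/C=C1/CC[C@H]([C@H]2CC[C@@H](C(C)=C)[C@@H]2O)OC1 | intermediate
25 | (1S,2R,5S)-2-(prop-1-en-2-yl)-5-[(2R,5Z)-5-{(4Z)-4-[(6R)-6-[(1S,2S,3S)-2-hydroxy-3-(prop-1-en-2-yl)cyclopentyl]dihydro-2H-pyran-3(4H)-ylidene]butylidene}oxan-2-yl]cyclopentan-1-ol (CNP0267443.2) | C=C(C)[C@H]1CC[C@H]([C@H]2CC/C(=C/CC/C=C3/CC[C@H]([C@H]4CC[C@@H](C(=C)C)[C@@H]4O)OC3)CO2)[C@H]1O | target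

**Totals and risks**

Total step count: 15. Longest linear sequence: 10 steps (2, 3, 4, 5, 6, 9, 10, 11, 12, 15).

Steps most likely to fail:

Step 4 (the new C-glycosylation; risks are low face selectivity at C6 and protodesilylation of 3). The fallback uses known chemistry, sets out from 6 (with 3) and comes back at 7. An achiral Lewis acid Hosomi–Sakurai C-glycosylation (Me3SiOTf 20 mol %, CH2Cl2, −78 °C) still fixes the cyclopentenyl centre by anti SE2' attack of the enantioenriched silane, but C6 is then set only by simple diastereoselection. It gives 7 together with its C6 epimer (6S)-6-[(1S)-cyclopent-2-en-1-yl]-2H-pyran-3(6H)-one F1; the two diastereomers are separated by chromatography and only 7 is carried on.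

Step 12 (risks are hydride attack on the wrong face of 17 and epimerisation or beta-elimination of this beta-alkoxy ketone). The fallback sets out from 16 and comes back at 18, replacing the redox pair of steps 11 and 12 by an SN2 inversion. Mitsunobu reaction of 16 (4-nitrobenzoic acid, PPh3, diisopropyl azodicarboxylate, THF, 0 to 20 °C) gives the inverted ester (1S,2R,5R)-2-(prop-1-en-2-yl)-5-[(8R)-1,4,7-trioxaspiro[4.5]decan-8-yl]cyclopentyl 4-nitrobenzoate F2. Methanolysis (K2CO3, MeOH) gives 18, which is deketalised with 2 M HCl as in step 12.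

Step 14 (risks are olefination at both ends of the bis-salt, enolisation of the alpha-alkoxy ketone, and incomplete Z selectivity that cannot be corrected on a phosphonium salt). The fallback sets out from 13 and comes back at 24, putting the linker on stepwise through neutral, separable intermediates. Commercial (4-hydroxybutyl)triphenylphosphonium bromide and KN(SiMe3)2 (2 equiv, THF, −78 °C) give the oxido ylide potassium 4-(triphenyl-λ5-phosphanylidene)butan-1-olate F3. This olefinates 13 to the diol (4Z)-4-{(6R)-6-[(1S,2S,3S)-2-hydroxy-3-(prop-1-en-2-yl)cyclopentyl]dihydro-2H-pyran-3(4H)-ylidene}butan-1-ol F4, from which any E isomer is removed on AgNO3-impregnated silica. Selective iodination of the primary hydroxyl (I2, PPh3, imidazole, CH2Cl2, 0 °C) gives (1S,2S,5S)-2-[(2R,5Z)-5-(4-iodobutylidene)oxan-2-yl]-5-(prop-1-en-2-yl)cyclopentan-1-ol F5. PPh3 in MeCN at 70 °C gives {(4Z)-4-[(6R)-6-[(1S,2S,3S)-2-hydroxy-3-(prop-1-en-2-yl)cyclopentyl]dihydro-2H-pyran-3(4H)-ylidene]butyl}triphenylphosphonium iodide F6, and KN(SiMe3)2 then gives ylide 24 for step 15.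

Further compounds
F1 | step 4 | (6S)-6-[(1S)-cyclopent-2-en-1-yl]-2H-pyran-3(6H)-one | O=C1C=C[C@@H]([C@H]2CCC=C2)OC1
F2 | step 12 | (1S,2R,5R)-2-(prop-1-en-2-yl)-5-[(8R)-1,4,7-trioxaspiro[4.5]decan-8-yl]cyclopentyl 4-nitrobenzoate | O1CCOC12CC[C@H]([C@H]3CC[C@H](C(C)=C)[C@@H]3OC(=O)c4ccc(cc4)[N+](=O)[O-])OC2
F3 | step 14 | potassium 4-(triphenyl-λ5-phosphanylidene)butan-1-olate | [K+].[O-]CCCC=P(c1ccccc1)(c1ccccc1)c1ccccc1
F4 | step 14 | (4Z)-4-{(6R)-6-[(1S,2S,3S)-2-hydroxy-3-(prop-1-en-2-yl)cyclopentyl]dihydro-2H-pyran-3(4H)-ylidene}butan-1-ol | OCCC/C=C1/CC[C@H]([C@H]2CC[C@@H](C(C)=C)[C@@H]2O)OC1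
F5 | step 14 | (1S,2S,5S)-2-[(2R,5Z)-5-(4-iodobutylidene)oxan-2-yl]-5-(prop-1-en-2-yl)cyclopentan-1-ol | ICCC/C=C1/CC[C@H]([C@H]2CC[C@@H](C(C)=C)[C@@H]2O)OC1
F6 | step 14 | {(4Z)-4-[(6R)-6-[(1S,2S,3S)-2-hydroxy-3-(prop-1-en-2-yl)cyclopentyl]dihydro-2H-pyran-3(4H)-ylidene]butyl}triphenylphosphonium iodide | [I-].c1ccc(cc1)[P+](c1ccccc1)(c1ccccc1)CCC/C=C1/CC[C@H]([C@H]2CC[C@@H](C(C)=C)[C@@H]2O)OC1
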